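**Retrosynthetic overview**
1. Target 24 ⇐ pentakis-MOM flavanone 22 (deprotection) ⇐ C2-epimer pair 21, resolved by asymmetric transfer hydrogenation.
2. 21 ⇐ 2'-hydroxychalcone 20 (oxa-Michael, closes ring C) ⇐ aryl cinnamate 19 by photo-Fries rearrangement. This is the key step: a radical pair forms C4–C4a, and the ester oxygen becomes O1.
3. 19 ⇐ aryl iodide 10 + (S)-lavandulylzinc iodide 18 (Negishi); 18 comes from an Evans deconjugative prenylation of a senecioyl imide.
4. 10 ⇐ iodophenol 6 + cinnamic acid 9 (Heck of 7 with acrylic acid); 6 ⇐ resorcinol by MOM protection, ortho-lithiation/iodination and Ir-catalysed C–H borylation/oxidation.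
5. Ring order: rings A and B both come preformed from resorcinol through 6; ring C is the only ring built, and it is built last (step 12).

Assumption: the descriptors read from the SMILES are (2S) at the flavanone carbon and (2R) at the side-chain carbon.

Abbreviations: MOM = methoxymethyl; MOMO = methoxymethoxy; Lav = (2R)-5-methyl-2-(prop-1-en-2-yl)hex-4-en-1-yl, as bonded to the arene.

**Route**

Step 1
Reactants: 1 resorcinol
Product: 2 1,3-bis(MOMO)benzene
Conditions: MOMCl, i-Pr2NEt, CH2Cl2, 0 °C to rt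
Reagents that add atoms: chloromethyl methyl ether, COCCl
Why: Williamson-type acetal ether formation protects both phenols as MOM ethers, which also serve as ortho-directing groups for step 2.

Step 2
Reactants: 2 1,3-bis(MOMO)benzene
Product: 4 2-iodo-1,3-bis(MOMO)benzene, via aryllithium 3 (not isolated)
Conditions: n-BuLi, THF, 0 °C; then I2, −78 °C to rt
Reagents that add atoms: n-butyllithium, [Li]CCCC (lithium of 3); iodine, II
Why: Directed ortho-metalation: the two MOM ethers jointly direct lithiation to the carbon between them, and iodine quench fixes the handle at that carbon.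

Step 3
Reactants: 4 2-iodo-1,3-bis(MOMO)benzene
Product: 6 4-iodo-3,5-bis(MOMO)phenol, via pinacol boronate 5 (not isolated)
Conditions: [Ir(OMe)(cod)]2 (1.5 mol %), 4,4'-di-tert-butyl-2,2'-bipyridine, B2pin2, THF, 80 °C; then 30 % aq. H2O2, NaOH, 0 °C
Reagents that add atoms: bis(pinacolato)diboron, CC1(C)OB(OC1(C)C)B1OC(C)(C)C(C)(C)O1 (boryl group of 5); hydrogen peroxide, OO (phenol oxygen of 6)
Why: Sterically controlled iridium-catalysed C–H borylation goes to the only C–H flanked by two hydrogens (para to iodine, the C–I bond is tolerated), and one-pot boronate oxidation gives the third oxygen.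

Step 4
Reactants: 6 4-iodo-3,5-bis(MOMO)phenol
Product: 7 2-iodo-1,3,5-tris(MOMO)benzene
Conditions: MOMCl, i-Pr2NEt, CH2Cl2, 0 °C to rt
Reagents that add atoms: chloromethyl methyl ether, COCCl
Why: MOM ether formation caps the free phenol so that the ring B half carries no acidic OH in the Heck reaction and esterification.

Step 5
Reactants: 7 2-iodo-1,3,5-tris(MOMO)benzene; 8 acrylic acid
Product: 9 (E)-3-[2,4,6-tris(MOMO)phenyl]prop-2-enoic acid
Conditions: Pd(OAc)2 (5 mol %), n-Bu4NCl, NaHCO3, DMF, 85 °C; work-up at pH 4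
Reagents that add atoms: none
Why: Heck reaction under ligand-free phase-transfer (Jeffery) conditions, which suit hindered electron-rich aryl iodides, gives the trans-cinnamic acid.

Step 6
Reactants: 6 4-iodo-3,5-bis(MOMO)phenol; 9 (E)-3-[2,4,6-tris(MOMO)phenyl]prop-2-enoic acid
Product: 10 4-iodo-3,5-bis(MOMO)phenyl (E)-3-[2,4,6-tris(MOMO)phenyl]prop-2-enoate
Conditions: EDC·HCl, DMAP (cat.), CH2Cl2, rt
Reagents that add atoms: none
Why: Steglich-type carbodiimide esterification joins the two ring halves through the oxygen that will become O1 and masks the phenol for the organozinc coupling.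

Step 7
Reactants: 11 3-methylbut-2-enoyl chloride
Product: 12 (4S)-4-benzyl-3-(3-methylbut-2-enoyl)-1,3-oxazolidin-2-one
Conditions: (S)-4-benzyl-1,3-oxazolidin-2-one, n-BuLi, THF, −78 °C; then 11, −78 to 0 °C
Reagents that add atoms: (S)-4-benzyl-1,3-oxazolidin-2-one, O=C1N[C@@H](Cc2ccccc2)CO1
Why: N-acylation of the lithiated Evans oxazolidinone installs the recoverable chiral auxiliary.

Step 8
Reactants: 12 (4S)-4-benzyl-3-(3-methylbut-2-enoyl)-1,3-oxazolidin-2-one; 13 1-bromo-3-methylbut-2-ene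
Product: 15 (4S)-4-benzyl-3-[(2S)-5-methyl-2-(prop-1-en-2-yl)hex-4-enoyl]-1,3-oxazolidin-2-one, via sodium dienolate 14 (not isolated)
Conditions: NaN(SiMe3)2, THF, −78 °C; then 13, −78 to −40 °C
Reagents that add atoms: sodium bis(trimethylsilyl)amide, [Na+].C[Si](C)(C)[N-][Si](C)(C)C (sodium of 14)
Why: Evans deconjugative α-alkylation: γ-deprotonation gives the chelated Z-dienolate, which is prenylated at the α-carbon on the face opposite the benzyl group; this sets the side-chain stereocentre as (2S) in the imide, and the minor diastereomer is removed by chromatography.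

Step 9
Reactants: 15 (4S)-4-benzyl-3-[(2S)-5-methyl-2-(prop-1-en-2-yl)hex-4-enoyl]-1,3-oxazolidin-2-one
Product: 16 (2S)-5-methyl-2-(prop-1-en-2-yl)hex-4-en-1-ol [(S)-lavandulol]
Conditions: LiBH4, MeOH (1 equiv), THF, 0 °C
Reagents that add atoms: none
Why: Reductive cleavage of the N-acyl oxazolidinone gives the primary alcohol without touching the β,γ-unsaturated stereocentre and returns the auxiliary.

Step 10
Reactants: 16 (S)-lavandulol
Product: 17 (3S)-3-(iodomethyl)-2,6-dimethylhepta-1,5-diene [(S)-lavandulyl iodide]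
Conditions: I2, PPh3, imidazole, CH2Cl2, 0 °C to rt
Reagents that add atoms: iodine, II
Why: Appel iodination is an SN2 displacement at the primary carbon, so the adjacent stereocentre is untouched.

Step 11
Reactants: 17 (S)-lavandulyl iodide; 10 4-iodo-3,5-bis(MOMO)phenyl (E)-3-[2,4,6-tris(MOMO)phenyl]prop-2-enoate
Product: 19 4-Lav-3,5-bis(MOMO)phenyl (E)-3-[2,4,6-tris(MOMO)phenyl]prop-2-enoate, via alkylzinc iodide 18 (not isolated)
Conditions: Zn dust, LiCl, THF, 40 °C; then 10, Pd(OAc)2 (3 mol %), SPhos (6 mol %), THF, 45 °C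
Reagents that add atoms: zinc, [Zn] (zinc of 18)
Why: Negishi coupling with a bulky biarylphosphine joins the primary alkylzinc to the di-ortho-alkoxy aryl iodide; the aryl ester and enoate are inert to RZnI, and the stereocentre β to zinc is carried over unchanged (now (2R) by priority rules).

Step 12 (key step)
Reactants: 19 4-Lav-3,5-bis(MOMO)phenyl (E)-3-[2,4,6-tris(MOMO)phenyl]prop-2-enoate
Product: 21 (2RS)-6-Lav-5,7-bis(MOMO)-2-[2,4,6-tris(MOMO)phenyl]chroman-4-one (about 1:1 C2 epimers), via chalcone 20 (not isolated)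
Conditions: hν (254 nm, quartz), degassed MeCN (5 mM), rt; then NaOAc, EtOH, reflux
Reagents that add atoms: none
Why: Photo-Fries rearrangement: excitation cleaves the ArO–C(O) bond homolytically and the caged cinnamoyl/aryloxyl radical pair recombines at an ortho carbon (para is blocked by Lav, both ortho carbons are equivalent), forming C4–C4a and leaving the ester oxygen as the only free OH, so the acetate-mediated oxa-Michael closure can give only the 6-substituted chromanone; C2 forms without control and is set in step 13.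

Step 13
Reactants: 21 (2RS)-6-Lav-5,7-bis(MOMO)-2-[2,4,6-tris(MOMO)phenyl]chroman-4-one
Product: 22 (2S)-6-Lav-5,7-bis(MOMO)-2-[2,4,6-tris(MOMO)phenyl]chroman-4-one
Conditions: RhCl[(R,R)-TsDPEN](C5Me5) (1 mol %), HCO2H/Et3N (5:2), EtOAc, 30 °C, stopped at about 55 % conversion
Reagents that add atoms: none
Why: Kinetic resolution by Noyori-type asymmetric transfer hydrogenation: the (R,R) catalyst gives (4R) carbinols and therefore reduces the matched (2R) epimer to the 2,4-cis flavan-4-ol much faster, leaving the (2S) ketone, which is how C2 is set; alkenes and MOM ethers are inert.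

Step 14
Reactants: 22 (2S)-6-Lav-5,7-bis(MOMO)-2-[2,4,6-tris(MOMO)phenyl]chroman-4-one
Product: 24 (2S)-5,7-dihydroxy-6-[(2R)-5-methyl-2-(prop-1-en-2-yl)hex-4-en-1-yl]-2-(2,4,6-trihydroxyphenyl)chroman-4-one, via pentakis-silyl ether 23 (not isolated)
Conditions: Me3SiOTf, 2,2'-bipyridyl, MeCN, 0 °C to rt; then H2O
Reagents that add atoms: trimethylsilyl trifluoromethanesulfonate, C[Si](C)(C)OS(=O)(=O)C(F)(F)F (silyl groups of 23)
Why: Silyl triflate/bipyridyl cleavage turns aryl MOM ethers into aryl silyl ethers that hydrolyse on adding water, a non-protic acetal cleavage chosen because the C2–O1 bond is a trihydroxybenzyl-type ether and the isopropenyl group is acid-sensitive; no stereocentre is touched.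

**Compound list**
1 | resorcinol (benzene-1,3-diol) | Oc1cccc(O)c1 | starting material
2 | 1,3-bis(methoxymethoxy)benzene | COCOc1cccc(OCOC)c1 | intermediate
3 | [2,6-bis(methoxymethoxy)phenyl]lithium | [Li]c1c(OCOC)cccc1OCOC | intermediate (not isolated)
4 | 2-iodo-1,3-bis(methoxymethoxy)benzene | COCOc1cccc(OCOC)c1I | intermediate
5 | 2-[4-iodo-3,5-bis(methoxymethoxy)phenyl]-4,4,5,5-tetramethyl-1,3,2-dioxaborolane | COCOc1cc(B2OC(C)(C)C(C)(C)O2)cc(OCOC)c1I | intermediate (not isolated)
6 | 4-iodo-3,5-bis(methoxymethoxy)phenol | COCOc1cc(O)cc(OCOC)c1I | intermediate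
7 | 2-iodo-1,3,5-tris(methoxymethoxy)benzene | COCOc1cc(OCOC)c(I)c(OCOC)c1 | intermediate
8 | acrylic acid (prop-2-enoic acid) | C=CC(=O)O | starting material
9 | (E)-3-[2,4,6-tris(methoxymethoxy)phenyl]prop-2-enoic acid | COCOc1cc(OCOC)c(/C=C/C(=O)O)c(OCOC)c1 | intermediate
10 | 4-iodo-3,5-bis(methoxymethoxy)phenyl (E)-3-[2,4,6-tris(methoxymethoxy)phenyl]prop-2-enoate | COCOc1cc(OCOC)c(/C=C/C(=O)Oc2cc(OCOC)c(I)c(OCOC)c2)c(OCOC)c1 | intermediate
11 | 3-methylbut-2-enoyl chloride | CC(C)=CC(=O)Cl | starting material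
12 | (4S)-4-benzyl-3-(3-methylbut-2-enoyl)-1,3-oxazolidin-2-one | CC(C)=CC(=O)N1[C@@H](Cc2ccccc2)COC1=O | intermediate
13 | 1-bromo-3-methylbut-2-ene (prenyl bromide) | CC(C)=CCBr | starting material
14 | sodium (Z)-dienolate of 12 | [Na+].C=C(C)/C=C(\[O-])N1[C@@H](Cc2ccccc2)COC1=O | intermediate (not isolated)
15 | (4S)-4-benzyl-3-[(2S)-5-methyl-2-(prop-1-en-2-yl)hex-4-enoyl]-1,3-oxazolidin-2-one | C=C(C)[C@H](CC=C(C)C)C(=O)N1[C@@H](Cc2ccccc2)COC1=O | intermediate
16 | (2S)-5-methyl-2-(prop-1-en-2-yl)hex-4-en-1-ol, (S)-lavandulol | C=C(C)[C@H](CC=C(C)C)CO | intermediate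
17 | (3S)-3-(iodomethyl)-2,6-dimethylhepta-1,5-diene, (S)-lavandulyl iodide | C=C(C)[C@H](CC=C(C)C)CI | intermediate
18 | [(2S)-5-methyl-2-(prop-1-en-2-yl)hex-4-en-1-yl]zinc iodide | C=C(C)[C@H](CC=C(C)C)C[Zn]I | intermediate (not isolated)
19 | 3,5-bis(methoxymethoxy)-4-[(2R)-5-methyl-2-(prop-1-en-2-yl)hex-4-en-1-yl]phenyl (E)-3-[2,4,6-tris(methoxymethoxy)phenyl]prop-2-enoate | C=C(C)[C@H](CC=C(C)C)Cc1c(OCOC)cc(OC(=O)/C=C/c2c(OCOC)cc(OCOC)cc2OCOC)cc1OCOC | intermediate
20 | (E)-1-{6-hydroxy-2,4-bis(methoxymethoxy)-3-[(2R)-5-methyl-2-(prop-1-en-2-yl)hex-4-en-1-yl]phenyl}-3-[2,4,6-tris(methoxymethoxy)phenyl]prop-2-en-1-one | C=C(C)[C@H](CC=C(C)C)Cc1c(OCOC)cc(O)c(C(=O)/C=C/c2c(OCOC)cc(OCOC)cc2OCOC)c1OCOC | intermediate (not isolated)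
21 | (2RS)-5,7-bis(methoxymethoxy)-6-[(2R)-5-methyl-2-(prop-1-en-2-yl)hex-4-en-1-yl]-2-[2,4,6-tris(methoxymethoxy)phenyl]chroman-4-one (mixture of C2 epimers) | C=C(C)[C@H](CC=C(C)C)Cc1c(OCOC)cc2OC(c3c(OCOC)cc(OCOC)cc3OCOC)CC(=O)c2c1OCOC | intermediate
22 | (2S)-5,7-bis(methoxymethoxy)-6-[(2R)-5-methyl-2-(prop-1-en-2-yl)hex-4-en-1-yl]-2-[2,4,6-tris(methoxymethoxy)phenyl]chroman-4-one | C=C(C)[C@H](CC=C(C)C)Cc1c(OCOC)cc2O[C@H](c3c(OCOC)cc(OCOC)cc3OCOC)CC(=O)c2c1OCOC | intermediate
23 | (2S)-6-[(2R)-5-methyl-2-(prop-1-en-2-yl)hex-4-en-1-yl]-5,7-bis(trimethylsilyloxy)-2-[2,4,6-tris(trimethylsilyloxy)phenyl]chroman-4-one | C=C(C)[C@H](CC=C(C)C)Cc1c(O[Si](C)(C)C)cc2O[C@H](c3c(O[Si](C)(C)C)cc(O[Si](C)(C)C)cc3O[Si](C)(C)C)CC(=O)c2c1O[Si](C)(C)C | intermediate (not isolated)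
24 | (2S)-5,7-dihydroxy-6-[(2R)-5-methyl-2-(prop-1-en-2-yl)hex-4-en-1-yl]-2-(2,4,6-trihydroxyphenyl)chroman-4-one | C=C(C)[C@H](CC=C(C)C)Cc1c(O)cc2c(c1O)C(=O)C[C@@H](c1c(O)cc(O)cc1O)O2 | target

**Step count and risks**

Total: 14 steps (telescoped operations counted once). Longest linear sequence: 10 steps (1 → 2 → 4 → 6 → 7 → 9 → 10 → 19 → 21 → 22 → 24; steps 1–6 and 11–14).

The three steps most likely to fail:

Step 12 (photo-Fries of the cinnamate). The cinnamoyl chromophore can drain the excitation into E/Z isomerisation, the chalcone acts as an inner filter, and arene–alkene photocycloaddition of the side chain is possible. The fallback sets out from 6 and 7 and comes back at 20. It transfers only an acetyl group photochemically and builds the enone afterwards. Phenol 6 is acetylated (Ac2O, pyridine) to 4-iodo-3,5-bis(methoxymethoxy)phenyl acetate F1. F1 is coupled with alkylzinc 18 as in step 11 to give 4-Lav-3,5-bis(methoxymethoxy)phenyl acetate F2. Photo-Fries rearrangement of this simple aryl acetate (254 nm, MeCN) gives 1-[6-hydroxy-3-Lav-2,4-bis(methoxymethoxy)phenyl]ethan-1-one F3. Iodide 7 is converted by iodine–lithium exchange (n-BuLi, THF, −78 °C) and DMF into 2,4,6-tris(methoxymethoxy)benzaldehyde F4. Claisen–Schmidt condensation of F3 with F4 (KOH, EtOH) gives chalcone 20, which is cyclised with NaOAc as in step 12.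

Step 13 (kinetic resolution). The ketone is flanked by a peri MOM ether and carries a very bulky 2-aryl group, so reduction may be slow or poorly selective. The fallback sets out from 21 and comes back at 22. The two C2 epimers are diastereomers and are separated physically by preparative HPLC on an amylose-type chiral stationary phase instead of chemically (no new compound, F0). The unwanted (2R) epimer is recycled by NaOAc equilibration through 20.

Step 14 (global MOM removal). Activation of the C4 carbonyl could open the C2–O1 bond (loss of C2 configuration), and the side chain could cyclise onto a neighbouring phenol. The fallback sets out from 21 and comes back at 24. It exchanges the protecting groups before C2 is resolved, so that the last step is a near-neutral ester cleavage. Unresolved 21 is deprotected with methanolic HCl to the (2RS)-pentaphenol F5 (24 together with its 2R epimer). Peracetylation (Ac2O, pyridine, DMAP) gives the (2RS)-pentaacetate F6. Transfer hydrogenation with RhCl[(R,R)-TsDPEN](C5Me5) as in step 13 removes the (2R) epimer as its flavan-4-ol and leaves the (2S)-pentaacetate F7. F7 is deacetylated with NH4OAc in aqueous MeOH at rt to give 24.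

**Further compounds**
F1 | step 12 | 4-iodo-3,5-bis(methoxymethoxy)phenyl acetate | CC(=O)Oc1cc(OCOC)c(I)c(OCOC)c1
F2 | step 12 | 3,5-bis(methoxymethoxy)-4-[(2R)-5-methyl-2-(prop-1-en-2-yl)hex-4-en-1-yl]phenyl acetate | C=C(C)[C@H](CC=C(C)C)Cc1c(OCOC)cc(OC(C)=O)cc1OCOC
F3 | step 12 | 1-{6-hydroxy-2,4-bis(methoxymethoxy)-3-[(2R)-5-methyl-2-(prop-1-en-2-yl)hex-4-en-1-yl]phenyl}ethan-1-one | C=C(C)[C@H](CC=C(C)C)Cc1c(OCOC)cc(O)c(C(C)=O)c1OCOC
F4 | step 12 | 2,4,6-tris(methoxymethoxy)benzaldehyde | COCOc1cc(OCOC)c(C=O)c(OCOC)c1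
F0 | step 13 | none | none
F5 | step 14 | (2RS)-5,7-dihydroxy-6-[(2R)-5-methyl-2-(prop-1-en-2-yl)hex-4-en-1-yl]-2-(2,4,6-trihydroxyphenyl)chroman-4-one | C=C(C)[C@H](CC=C(C)C)Cc1c(O)cc2c(c1O)C(=O)CC(c1c(O)cc(O)cc1O)O2
F6 | step 14 | (2RS)-5,7-diacetoxy-6-[(2R)-5-methyl-2-(prop-1-en-2-yl)hex-4-en-1-yl]-2-(2,4,6-triacetoxyphenyl)chroman-4-one | C=C(C)[C@H](CC=C(C)C)Cc1c(OC(C)=O)cc2c(c1OC(C)=O)C(=O)CC(c1c(OC(C)=O)cc(OC(C)=O)cc1OC(C)=O)O2
F7 | step 14 | (2S)-5,7-diacetoxy-6-[(2R)-5-methyl-2-(prop-1-en-2-yl)hex-4-en-1-yl]-2-(2,4,6-triacetoxyphenyl)chroman-4-one | C=C(C)[C@H](CC=C(C)C)Cc1c(OC(C)=O)cc2c(c1OC(C)=O)C(=O)C[C@@H](c1c(OC(C)=O)cc(OC(C)=O)cc1OC(C)=O)O2
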